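**Strategy.** Ring C is cut at C2–C3 and O1–C8a. The feature exploited is that C2 is a benzylic carbinol carbon beta to the C4 ketone, while C8a sits ortho to that same acyl group on ring A and is therefore open to SNAr. In one flask, a chiral oxazaborolidinone-catalysed Mukaiyama aldol joins the trimethylsilyl enol ether of a 2-fluoroacetophenone (carrying the silyl-protected hydroxyprenyl chain and the methoxy group) to bis-silylated protocatechualdehyde, setting C2. Substoichiometric fluoride then unmasks the aldol oxygen, which displaces the ortho fluoride and closes ring C. Global desilylation gives the target.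

Key step: step 7

Remark on the chemistry: positions are numbered as in flavanones (O1, C2, C3, C4, C4a, C5 to C8, C8a; rings A, B, C). The sense of induction in step 7 is assumed from the accepted shielding model of the tryptophan-derived oxazaborolidinone ((R)-catalyst leaves the si face of the bound aldehyde open); if the sense proved opposite, the (S)-tryptophan-derived catalyst would be used.

**Step 1**
Reactants: 1 2-methyl-2-vinyloxirane (racemic)
Product: 2 (2E)-4-chloro-2-methylbut-2-en-1-ol
Conditions: TiCl4, CH2Cl2, −85 °C; aqueous work-up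
Reagents that add atoms: TiCl4, Cl[Ti](Cl)(Cl)Cl
Why: Lewis-acid-mediated SN2' opening of the vinyl epoxide, in which titanium binds the epoxide oxygen and chloride is delivered to the vinyl terminus of the s-trans conformer, should place CH2Cl trans to CH2OH and give the (E)-alkene.

**Step 2**
Reactants: 2 (2E)-4-chloro-2-methylbut-2-en-1-ol
Product: 3 tert-butyl{[(2E)-4-chloro-2-methylbut-2-en-1-yl]oxy}dimethylsilane
Conditions: TBSCl, imidazole, DMF, 0 °C → rt
Reagents that add atoms: TBSCl, CC(C)(C)[Si](C)(C)Cl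
Why: Imidazole-promoted silylation of the primary alcohol is standard and should leave the allylic chloride and the alkene geometry untouched.

**Step 3**
Reactants: 4 1-bromo-2-fluoro-4-methoxybenzene; 3 tert-butyl{[(2E)-4-chloro-2-methylbut-2-en-1-yl]oxy}dimethylsilane
Product: 7 {[(2E)-4-(3-bromo-2-fluoro-6-methoxyphenyl)-2-methylbut-2-en-1-yl]oxy}(tert-butyl)dimethylsilane, via aryllithium 5 (not isolated), via arylcopper 6 (not isolated)
Conditions: LiN(i-Pr)2, THF, −78 °C; CuBr·SMe2, −78 → −40 °C; then 3, −40 °C → rt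
Reagents that add atoms: none
Why: Directed ortho-metalation removes the most acidic proton, flanked by F and OMe, without touching the bromide; transmetalation to copper suppresses LiF loss, and the arylcopper should displace chloride at the unhindered primary carbon (SN2 allylation, as in copper-mediated prenylation) with the (E) geometry retained.

**Step 4**
Reactants: 7 {[(2E)-4-(3-bromo-2-fluoro-6-methoxyphenyl)-2-methylbut-2-en-1-yl]oxy}(tert-butyl)dimethylsilane
Product: 10 1-{3-[(2E)-4-{[tert-butyl(dimethyl)silyl]oxy}-3-methylbut-2-en-1-yl]-2-fluoro-4-methoxyphenyl}ethan-1-one, via aryllithium 8 (not isolated), via tetrahedral lithium adduct 9 (not isolated)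
Conditions: n-BuLi, THF, −78 °C; N-methoxy-N-methylacetamide, −78 → −20 °C; aq. NH4Cl
Reagents that add atoms: N-methoxy-N-methylacetamide, CC(=O)N(C)OC
Why: Bromine–lithium exchange at −78 °C should outrun LiF elimination and benzylic deprotonation, and the aryllithium adds only once to the amide because the chelated adduct collapses to the ketone on work-up (Weinreb ketone synthesis).

**Step 5**
Reactants: 10 1-{3-[(2E)-4-{[tert-butyl(dimethyl)silyl]oxy}-3-methylbut-2-en-1-yl]-2-fluoro-4-methoxyphenyl}ethan-1-one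
Product: 11 tert-butyl{[(2E)-4-(2-fluoro-6-methoxy-3-{1-[(trimethylsilyl)oxy]ethenyl}phenyl)-2-methylbut-2-en-1-yl]oxy}dimethylsilane
Conditions: TMSOTf, Et3N, CH2Cl2, 0 °C
Reagents that add atoms: TMSOTf, C[Si](C)(C)OS(=O)(=O)C(F)(F)F
Why: Soft enolisation and O-silylation of the aryl methyl ketone, which can enolise on one side only, should give the terminal enol silane; the product would be used crude.

**Step 6**
Reactants: 12 3,4-dihydroxybenzaldehyde
Product: 13 3,4-bis[(triisopropylsilyl)oxy]benzaldehyde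
Conditions: TIPSCl, imidazole, DMF, rt
Reagents that add atoms: TIPSCl, CC(C)[Si](Cl)(C(C)C)C(C)C
Why: Standard silylation of both phenols; the bulky triisopropylsilyl groups are chosen so that they should resist the substoichiometric fluoride of step 7 yet fall in the final fluoride treatment.

**Step 7**
Reactants: 11 tert-butyl{[(2E)-4-(2-fluoro-6-methoxy-3-{1-[(trimethylsilyl)oxy]ethenyl}phenyl)-2-methylbut-2-en-1-yl]oxy}dimethylsilane; 13 3,4-bis[(triisopropylsilyl)oxy]benzaldehyde
Product: 16 (2S)-2-{3,4-bis[(triisopropylsilyl)oxy]phenyl}-8-[(2E)-4-{[tert-butyl(dimethyl)silyl]oxy}-3-methylbut-2-en-1-yl]-7-methoxy-2,3-dihydro-4H-chromen-4-one, via (3S)-trimethylsilyl aldol ether 14 (not isolated), via tetrabutylammonium aldolate 15 (not isolated)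
Conditions: 13 (1.2 equiv), (4R)-2-butyl-4-(1H-indol-3-ylmethyl)-3-[(4-methylphenyl)sulfonyl]-1,3,2-oxazaborolidin-5-one (20 mol %), EtCN, −78 °C; then Bu4N[Ph3SiF2] (0.4 equiv), THF, −78 → −20 °C; pH 7 buffer
Reagents that add atoms: none
Why: The boron Lewis acid activates aldehyde 13 and enol silane 11 adds to its si face (Mukaiyama aldol with silyl transfer), forming C2–C3 and the (S)-silyl ether 14; fluoride then cleaves only the labile O–SiMe3 bond, and the tetrabutylammonium alkoxide 15 attacks C8a and expels fluoride, forming O1–C8a while the released fluoride carries the chain on. The closest known reaction types are the oxazaborolidinone-catalysed Mukaiyama aldol of aryl methyl ketone enol silanes with aromatic aldehydes and the fluoride-triggered desilylative SNAr etherification of ortho-acyl aryl fluorides. Ring C closes by intramolecular addition–elimination, formally a 6-endo-trig attack on C8a in which the charge passes through C4a into the C4 carbonyl (Meisenheimer intermediate). C2 is set by the catalyst, whose indolylmethyl group shields the re face of the boron-bound aldehyde, and it is not touched in the ring closure because the C2–O bond is never broken. The step needs enantiofacial control (catalyst), chemoselective desilylation (trimethylsilyl ether against the bulky aryl triisopropylsilyl and primary tert-butyldimethylsilyl ethers, secured by substoichiometric fluoride and low temperature) and ring closure faster than retro-aldol cleavage or E1cB dehydration of 15 (secured by the naked alkoxide, the ortho-acyl activation and the six-membered transition state).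

**Step 8**
Reactants: 16 (2S)-2-{3,4-bis[(triisopropylsilyl)oxy]phenyl}-8-[(2E)-4-{[tert-butyl(dimethyl)silyl]oxy}-3-methylbut-2-en-1-yl]-7-methoxy-2,3-dihydro-4H-chromen-4-one
Product: 17 (2S)-2-(3,4-dihydroxyphenyl)-8-[(2E)-4-hydroxy-3-methylbut-2-en-1-yl]-7-methoxy-2,3-dihydro-4H-chromen-4-one
Conditions: Bu4NF (4 equiv), AcOH (4 equiv), THF, 0 °C → rt
Reagents that add atoms: none
Why: Fluoride-mediated cleavage of all three Si–O bonds (global desilylation); the acetic acid buffer keeps the phenols protonated, so no phenoxide-triggered ring opening should scramble C2, and the alkene, ketone and methyl ether are inert.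

**Compound list**
1 | 2-methyl-2-vinyloxirane (racemic) | C=CC1(C)CO1 | starting material
2 | (2E)-4-chloro-2-methylbut-2-en-1-ol | ClC/C=C(\C)CO | intermediate
3 | tert-butyl{[(2E)-4-chloro-2-methylbut-2-en-1-yl]oxy}dimethylsilane | ClC/C=C(\C)CO[Si](C)(C)C(C)(C)C | intermediate
4 | 1-bromo-2-fluoro-4-methoxybenzene | COc1ccc(Br)c(F)c1 | starting material
5 | (3-bromo-2-fluoro-6-methoxyphenyl)lithium (not isolated) | COc1ccc(Br)c(F)c1[Li] | intermediate
6 | (3-bromo-2-fluoro-6-methoxyphenyl)copper (not isolated) | COc1ccc(Br)c(F)c1[Cu] | intermediate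
7 | {[(2E)-4-(3-bromo-2-fluoro-6-methoxyphenyl)-2-methylbut-2-en-1-yl]oxy}(tert-butyl)dimethylsilane | COc1ccc(Br)c(F)c1C/C=C(\C)CO[Si](C)(C)C(C)(C)C | intermediate
8 | {3-[(2E)-4-{[tert-butyl(dimethyl)silyl]oxy}-3-methylbut-2-en-1-yl]-2-fluoro-4-methoxyphenyl}lithium (not isolated) | COc1ccc([Li])c(F)c1C/C=C(\C)CO[Si](C)(C)C(C)(C)C | intermediate
9 | lithium 1-{3-[(2E)-4-{[tert-butyl(dimethyl)silyl]oxy}-3-methylbut-2-en-1-yl]-2-fluoro-4-methoxyphenyl}-1-[methoxy(methyl)amino]ethan-1-olate (tetrahedral adduct, not isolated) | COc1ccc(C(C)(O[Li])N(C)OC)c(F)c1C/C=C(\C)CO[Si](C)(C)C(C)(C)C | intermediate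
10 | 1-{3-[(2E)-4-{[tert-butyl(dimethyl)silyl]oxy}-3-methylbut-2-en-1-yl]-2-fluoro-4-methoxyphenyl}ethan-1-one | COc1ccc(C(C)=O)c(F)c1C/C=C(\C)CO[Si](C)(C)C(C)(C)C | intermediate
11 | tert-butyl{[(2E)-4-(2-fluoro-6-methoxy-3-{1-[(trimethylsilyl)oxy]ethenyl}phenyl)-2-methylbut-2-en-1-yl]oxy}dimethylsilane | COc1ccc(C(=C)O[Si](C)(C)C)c(F)c1C/C=C(\C)CO[Si](C)(C)C(C)(C)C | intermediate
12 | 3,4-dihydroxybenzaldehyde | O=Cc1ccc(O)c(O)c1 | starting material
13 | 3,4-bis[(triisopropylsilyl)oxy]benzaldehyde | O=Cc1ccc(O[Si](C(C)C)(C(C)C)C(C)C)c(O[Si](C(C)C)(C(C)C)C(C)C)c1 | intermediate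
14 | (3S)-3-{3,4-bis[(triisopropylsilyl)oxy]phenyl}-1-{3-[(2E)-4-{[tert-butyl(dimethyl)silyl]oxy}-3-methylbut-2-en-1-yl]-2-fluoro-4-methoxyphenyl}-3-[(trimethylsilyl)oxy]propan-1-one (not isolated) | COc1ccc(C(=O)C[C@H](O[Si](C)(C)C)c2ccc(O[Si](C(C)C)(C(C)C)C(C)C)c(O[Si](C(C)C)(C(C)C)C(C)C)c2)c(F)c1C/C=C(\C)CO[Si](C)(C)C(C)(C)C | intermediate
15 | tetrabutylammonium (1S)-1-{3,4-bis[(triisopropylsilyl)oxy]phenyl}-3-{3-[(2E)-4-{[tert-butyl(dimethyl)silyl]oxy}-3-methylbut-2-en-1-yl]-2-fluoro-4-methoxyphenyl}-3-oxopropan-1-olate (not isolated) | COc1ccc(C(=O)C[C@H]([O-])c2ccc(O[Si](C(C)C)(C(C)C)C(C)C)c(O[Si](C(C)C)(C(C)C)C(C)C)c2)c(F)c1C/C=C(\C)CO[Si](C)(C)C(C)(C)C.CCCC[N+](CCCC)(CCCC)CCCC | intermediate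
16 | (2S)-2-{3,4-bis[(triisopropylsilyl)oxy]phenyl}-8-[(2E)-4-{[tert-butyl(dimethyl)silyl]oxy}-3-methylbut-2-en-1-yl]-7-methoxy-2,3-dihydro-4H-chromen-4-one | COc1ccc2c(c1C/C=C(\C)CO[Si](C)(C)C(C)(C)C)O[C@H](c1ccc(O[Si](C(C)C)(C(C)C)C(C)C)c(O[Si](C(C)C)(C(C)C)C(C)C)c1)CC2=O | intermediate
17 | (2S)-2-(3,4-dihydroxyphenyl)-8-[(2E)-4-hydroxy-3-methylbut-2-en-1-yl]-7-methoxy-2,3-dihydro-4H-chromen-4-one | COc1ccc2c(c1C/C=C(\C)CO)O[C@H](c1ccc(O)c(O)c1)CC2=O | target

**Step count.** Total: 8 steps. Longest linear sequence: 7 steps (steps 1, 2, 3, 4, 5, 7, 8); step 6 is a one-step side branch.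

**Steps most likely to fail**

Step 7. The free alkoxide may fragment by retro-aldol cleavage and re-add without facial control, or dehydrate by E1cB, before it closes ring C. Facial control may also be weaker with the electron-rich aldehyde, and fluoride may strip aryl silyl ethers. The fallback sets out from enol silane 11 and aldehyde 13 and separates the two bond formations. A SiCl4-mediated aldol under Lewis-base catalysis by a chiral 1,1'-binaphthyl-2,2'-diamine-derived bisphosphoramide (the enantiomer that directs si-face attack; CH2Cl2, −78 °C), followed by aqueous KF/NaHCO3 work-up, should give the isolated (3S)-3-{3,4-bis[(triisopropylsilyl)oxy]phenyl}-1-{3-[(2E)-4-{[tert-butyl(dimethyl)silyl]oxy}-3-methylbut-2-en-1-yl]-2-fluoro-4-methoxyphenyl}-3-hydroxypropan-1-one F1. Its sodium alkoxide (NaH, THF, −20 → 0 °C) should then close ring C by SNAr, with NaF precipitating and no fluoride in solution, and the route is rejoined at 16.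

Step 3. The arylcopper may attack the substituted allylic terminus (SN2' path), the allylic chloride may couple slowly, or aryllithium 5 may lose LiF before transmetalation. The fallback sets out from 4 and builds the chain by metathesis. Arylcopper 6, made as before, would be quenched with allyl bromide to give 1-bromo-2-fluoro-4-methoxy-3-(prop-2-en-1-yl)benzene F2. Cross-metathesis with methacrolein (second-generation Grubbs catalyst, CH2Cl2, 40 °C) should give (2E)-4-(3-bromo-2-fluoro-6-methoxyphenyl)-2-methylbut-2-enal F3, the (E) geometry arising under thermodynamic control. Luche reduction (NaBH4, CeCl3·7H2O, MeOH, 0 °C) should give (2E)-4-(3-bromo-2-fluoro-6-methoxyphenyl)-2-methylbut-2-en-1-ol F4, and silylation (TBSCl, imidazole) returns to 7. Steps 1 and 2 are then not needed.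

Step 4. The ortho-fluoroaryllithium may lose LiF (aryne formation), or the benzylic–allylic CH2 may be deprotonated during the exchange. The fallback sets out from 7 and uses magnesium. Bromine–magnesium exchange with i-PrMgCl·LiCl (THF, 0 °C) should give {3-[(2E)-4-{[tert-butyl(dimethyl)silyl]oxy}-3-methylbut-2-en-1-yl]-2-fluoro-4-methoxyphenyl}magnesium chloride F5, which does not eliminate fluoride. Addition to acetaldehyde should give racemic 1-{3-[(2E)-4-{[tert-butyl(dimethyl)silyl]oxy}-3-methylbut-2-en-1-yl]-2-fluoro-4-methoxyphenyl}ethan-1-ol F6, and Dess–Martin oxidation (CH2Cl2, NaHCO3, rt) returns to 10.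

**Further compounds**
F1 | step 7 | (3S)-3-{3,4-bis[(triisopropylsilyl)oxy]phenyl}-1-{3-[(2E)-4-{[tert-butyl(dimethyl)silyl]oxy}-3-methylbut-2-en-1-yl]-2-fluoro-4-methoxyphenyl}-3-hydroxypropan-1-one | COc1ccc(C(=O)C[C@H](O)c2ccc(O[Si](C(C)C)(C(C)C)C(C)C)c(O[Si](C(C)C)(C(C)C)C(C)C)c2)c(F)c1C/C=C(\C)CO[Si](C)(C)C(C)(C)C
F2 | step 3 | 1-bromo-2-fluoro-4-methoxy-3-(prop-2-en-1-yl)benzene | COc1ccc(Br)c(F)c1CC=C
F3 | step 3 | (2E)-4-(3-bromo-2-fluoro-6-methoxyphenyl)-2-methylbut-2-enal | COc1ccc(Br)c(F)c1C/C=C(\C)C=O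
F4 | step 3 | (2E)-4-(3-bromo-2-fluoro-6-methoxyphenyl)-2-methylbut-2-en-1-ol | COc1ccc(Br)c(F)c1C/C=C(\C)CO
F5 | step 4 | {3-[(2E)-4-{[tert-butyl(dimethyl)silyl]oxy}-3-methylbut-2-en-1-yl]-2-fluoro-4-methoxyphenyl}magnesium chloride | COc1ccc([Mg]Cl)c(F)c1C/C=C(\C)CO[Si](C)(C)C(C)(C)C
F6 | step 4 | 1-{3-[(2E)-4-{[tert-butyl(dimethyl)silyl]oxy}-3-methylbut-2-en-1-yl]-2-fluoro-4-methoxyphenyl}ethan-1-ol (racemic) | COc1ccc(C(C)O)c(F)c1C/C=C(\C)CO[Si](C)(C)C(C)(C)C
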